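## Retrosynthetic overview

1. The last ring is the 3(2H)-furanone (O, C3, C2, C1, C10). It is closed in the same operation that closes the ten-membered carbocycle: a palladium-catalysed carbonylative Sonogashira macrocyclization in which CO becomes C3 (bonds C3–C4 and C2–C3), then an amine-relayed cyclodehydration in the same flask (bond O–C3).
2. Enabling feature: C3, shared by the furanone and the carbocycle, sits at acyl oxidation level between vinyl carbon C4 (of the Z C4=C5 alkene) and C2. The unit O–C3=C2–C1=O is the cyclodehydrated form of a 4-hydroxy-2-yn-1-one whose hydroxyl is the tertiary C10–OH, so the seco precursor needs only a (Z)-vinyl iodide and a terminal tertiary propargylic alcohol.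
3. The precursor gets its (Z)-vinyl iodide by iodo-Wittig olefination of a C5 aldehyde, its 8-O-isovalerate and 9-O-silyl ether after acetonide removal, and carries the α-methylene group masked as a Mannich base.
4. The C7–C8 bond comes from decarboxylative radical conjugate addition of an L-tartrate-derived dioxolanyl radical to (S)-5-(silyloxymethyl)butenolide (sets C7 and C8). C10 comes from chelate-controlled MeMgBr addition to a tartrate ynone; C6, C8 and C9 come from the chiral pool.
5. Ring order: γ-lactone (chiral pool), then ten-membered carbocycle, then furanone (both in step 14, furanone last), then unmasking of the methylene group and of O9.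

Key step: step 14

Remark: locants C1–C15 are germacrane numbers (C1 furanone C=O, C3 enol-ether carbon, C6 lactone CH–O, C10 oxygenated quaternary carbon, C12 lactone C=O); the target is (6R,7S,8S,9R,10R); the C11 configuration of the Mannich base (expected trans to the C7 substituent) is immaterial because C11 becomes sp2 again.

## Route

Step 1
Reactants: 1 (S)-5-(hydroxymethyl)furan-2(5H)-one
Product: 2 (S)-5-[(tert-butyldiphenylsilyloxy)methyl]furan-2(5H)-one
Conditions: TBDPSCl, imidazole, CH2Cl2, 0 °C → rt
Reagents that add atoms: tert-butyl(chloro)diphenylsilane, CC(C)(C)[Si](Cl)(c1ccccc1)c1ccccc1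
Why: Routine silyl ether formation at a primary alcohol; C6 comes unchanged from the chiral pool and the bulky silyloxymethyl group later shields one face of the butenolide.

Step 2
Reactants: 3 dimethyl (4R,5R)-2,2-dimethyl-1,3-dioxolane-4,5-dicarboxylate
Product: 4 potassium (4R,5R)-5-(methoxycarbonyl)-2,2-dimethyl-1,3-dioxolane-4-carboxylate
Conditions: KOH (1.0 equiv), MeOH, 0 °C → rt
Reagents that add atoms: potassium hydroxide, [K+].[OH-]
Why: Mono-saponification of a C2-symmetric diester (ester hydrolysis); the carboxylate formed deactivates the molecule towards a second hydrolysis and the two ester groups are homotopic, so no selectivity problem arises.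

Step 3
Reactants: 4 potassium (4R,5R)-5-(methoxycarbonyl)-2,2-dimethyl-1,3-dioxolane-4-carboxylate; 5 ethynyltri(propan-2-yl)silane
Product: 7 methyl (4R,5R)-2,2-dimethyl-5-[3-(triisopropylsilyl)prop-2-ynoyl]-1,3-dioxolane-4-carboxylate, via acid chloride 6 (not isolated)
Conditions: (COCl)2, DMF (cat.), CH2Cl2, 0 °C; then 5, PdCl2(PPh3)2 (2 mol %), CuI (4 mol %), Et3N (1.2 equiv), THF, rt
Reagents that add atoms: none
Why: Acid chloride formation from the potassium salt avoids free HCl near the acetonide, and the acyl Sonogashira coupling (palladium/copper acylation of a terminal alkyne) gives the ynone without touching the methyl ester; the trans-dioxolane, being the more stable arrangement, should be retained.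

Step 4
Reactants: 7 methyl (4R,5R)-2,2-dimethyl-5-[3-(triisopropylsilyl)prop-2-ynoyl]-1,3-dioxolane-4-carboxylate
Product: 8 methyl (4R,5R)-5-[(2S)-2-hydroxy-4-(triisopropylsilyl)but-3-yn-2-yl]-2,2-dimethyl-1,3-dioxolane-4-carboxylate
Conditions: MeMgBr (1.3 equiv), CH2Cl2/Et2O, −78 °C; aq. NH4Cl
Reagents that add atoms: methylmagnesium bromide, C[Mg]Br
Why: Cram-chelate 1,2-addition of a Grignard reagent: magnesium bridges the ketone oxygen and the C9 dioxolane oxygen so that methyl attacks the face away from C8, which should give the 9,10-anti tertiary alcohol (C10 as in the target); the ynone reacts much faster than the ester at −78 °C and the triisopropylsilyl group blocks conjugate addition.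

Step 5
Reactants: 8 methyl (4R,5R)-5-[(2S)-2-hydroxy-4-(triisopropylsilyl)but-3-yn-2-yl]-2,2-dimethyl-1,3-dioxolane-4-carboxylate
Product: 9 (4R,5R)-5-[(2S)-2-hydroxy-4-(triisopropylsilyl)but-3-yn-2-yl]-2,2-dimethyl-1,3-dioxolane-4-carboxylic acid
Conditions: LiOH·H2O, THF/H2O, 0 °C → rt; then 1 M HCl to pH 3, 0 °C
Reagents that add atoms: lithium hydroxide, [Li+].[OH-]
Why: Ester saponification; the trans arrangement on the dioxolane prevents lactonization onto the tertiary hydroxyl, and epimerization at the carboxyl-bearing carbon would not matter because this centre becomes a radical in the next step.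

Step 6
Reactants: 9 (4R,5R)-5-[(2S)-2-hydroxy-4-(triisopropylsilyl)but-3-yn-2-yl]-2,2-dimethyl-1,3-dioxolane-4-carboxylic acid; 2 (S)-5-[(tert-butyldiphenylsilyloxy)methyl]furan-2(5H)-one
Product: 10 silyl-protected trans-lactone acetonide (C7–C8 coupled product)
Conditions: Ir[dF(CF3)ppy]2(dtbbpy)PF6 (1 mol %), K2HPO4, 2 (1.5 equiv), DMF, 450 nm LEDs, rt
Reagents that add atoms: none
Why: Photoredox decarboxylative Giese addition (radical conjugate addition): oxidation of the carboxylate and loss of CO2 give the nucleophilic dioxolan-4-yl radical (polarity reversal at C8), which adds to the butenolide β-carbon; C7 should be set anti to the C6 silyloxymethyl group (trans-lactone) and C8 anti to the bulky C9 substituent on the dioxolane (trans-acetonide), both by substrate control.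

Step 7
Reactants: 10 silyl-protected trans-lactone acetonide
Product: 11 Mannich base (C11 dimethylaminomethyl lactone)
Conditions: LiN(iPr)2 (2.2 equiv), THF, −78 °C; CH2=NMe2+ I− (2.5 equiv), −78 → 0 °C; aq. NaHCO3
Reagents that add atoms: N,N-dimethylmethyleneiminium iodide (Eschenmoser's salt), C=[N+](C)C.[I-]
Why: Mannich reaction of the lactone enolate (the tertiary alkoxide is a spectator and any O-aminomethyl aminal hydrolyses on work-up); the aminomethyl group should enter trans to the C7 substituent and acts as a masked α-methylene group that cannot take part in Heck or amine chemistry later.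

Step 8
Reactants: 11 Mannich base
Product: 12 hydroxymethyl lactone with terminal alkyne
Conditions: TBAF (2.5 equiv), THF, 0 °C → rt; aq. NH4Cl
Reagents that add atoms: none
Why: Fluoride-induced desilylation cleaves the O–Si and the C(sp)–Si bond in one operation, while acetonide, lactone and Mannich base are inert to fluoride.

Step 9
Reactants: 12 hydroxymethyl lactone with terminal alkyne
Product: 13 C5 aldehyde
Conditions: SO3·pyridine, DMSO, iPr2NEt, CH2Cl2, 0 °C
Reagents that add atoms: none
Why: Parikh–Doering oxidation (activated-DMSO oxidation) tolerates the tertiary amine, the tertiary alcohol and the alkyne and should not epimerize the α-oxygenated aldehyde at 0 °C.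

Step 10
Reactants: 13 C5 aldehyde
Product: 14 (Z)-vinyl iodide acetonide
Conditions: EtPPh3I, n-BuLi, THF, 0 °C; I2, −78 °C; NaN(SiMe3)2, −78 → −20 °C; then 13, −78 → −20 °C
Reagents that add atoms: ethyltriphenylphosphonium iodide, CC[P+](c1ccccc1)(c1ccccc1)c1ccccc1.[I-]; iodine, II
Why: Stork–Zhao-type Wittig olefination with the α-iodoethylidene ylide, which under kinetic control at low temperature gives (Z)-2-iodo-2-alkenes (iodine cis to the chain, here cis to C6); the ylide is not basic enough to deprotonate the alkyne or the tertiary alcohol.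

Step 11
Reactants: 14 (Z)-vinyl iodide acetonide
Product: 15 8,9,10-triol
Conditions: 1 M aq. HCl, THF, rt; then aq. NaHCO3
Reagents that add atoms: none
Why: Acid-catalysed acetal hydrolysis; vinyl iodide, lactone, protonated Mannich base and propargylic alcohol should tolerate dilute aqueous acid at room temperature.

Step 12
Reactants: 15 8,9,10-triol
Product: 16 8-O-isovalerate
Conditions: isovaleric anhydride (1.05 equiv), Et3N, DMAP (5 mol %), CH2Cl2, −40 → −20 °C
Reagents that add atoms: 3-methylbutanoic anhydride, CC(C)CC(=O)OC(=O)CC(C)C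
Why: Regioselective DMAP-catalysed acylation: O10 is tertiary and O9 is neopentyl-like (next to the fully substituted C10 and hydrogen-bonded to its hydroxyl), so one equivalent of anhydride at low temperature should esterify O8, and the low temperature suppresses acyl migration.

Step 13
Reactants: 16 8-O-isovalerate
Product: 17 seco precursor (8-O-isovaleryl-9-O-TBS iodo-alkyne)
Conditions: TBSOTf (1.1 equiv), 2,6-lutidine, CH2Cl2, −78 °C
Reagents that add atoms: tert-butyldimethylsilyl trifluoromethanesulfonate, CC(C)(C)[Si](C)(C)OS(=O)(=O)C(F)(F)F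
Why: Silyl triflate silylation at −78 °C distinguishes the secondary C9 hydroxyl from the tertiary C10 hydroxyl; the silyl ether blocks 8→9 acyl migration and keeps O9 out of the key step.

Step 14
Reactants: 17 seco precursor (8-O-isovaleryl-9-O-TBS iodo-alkyne)
Product: 20 9-O-TBS-13-(dimethylamino)-11,13-dihydrolobatin B, via macrocyclic enynone 18 (not isolated), via enaminone 19 (not isolated)
Conditions: PdCl2(PPh3)2 (10 mol %), CuI (10 mol %), Et3N, CO (1 atm), THF, 40 °C, slow addition of 17 (final 2 mM); then Et2NH, rt; then AcOH/H2O, rt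
Reagents that add atoms: carbon monoxide, [C-]#[O+]; water, O
Why: Proposed new method: zerovalent palladium adds oxidatively to the (Z)-vinyl iodide with retention, CO inserts to give the C3 acylpalladium, and copper-acetylide transmetalation/reductive elimination joins C3 to C2, closing the ten-membered carbocycle as the strained enynone 18; Et2NH then adds to C1 (strain-accelerated conjugate addition) to give enaminone 19, the tertiary C10 hydroxyl adds to the C3 carbonyl, and aqueous acid completes dehydration and iminium hydrolysis to the 3(2H)-furanone. The closest known reactions are the intermolecular three-component synthesis of 3(2H)-furanones from aryl or vinyl halides, CO and tertiary propargylic alcohols, the amine-relayed cyclization of 4-hydroxy-2-yn-1-ones, and carbonylative cross-coupling macrocyclizations; what has not been shown is a carbonylative Sonogashira coupling that closes a ten-membered cycloalkynone, which is why the label is used. Ring closures: the carbocycle closes by C2–C3 reductive elimination from an eleven-membered acyl(alkynyl)palladacycle (end-to-end macrocyclization), and the furanone by 5-exo-trig attack of O10 on the C3 carbonyl of 19 followed by loss of water (direct closure onto the linear ynone 18 is geometrically impossible, hence the amine relay). No stereocentre is created: C6–C10 are carried in unchanged and the Z geometry of C4=C5 is that of the vinyl iodide. Required selectivities and their origin: carbonylative over direct coupling because CO insertion into vinylpalladium is fast and the direct product would be a nine-membered enyne; cyclization over oligomerization through slow addition at about 2 mM and the cis C4=C5 turn; O10 rather than O9 attack and no 8→9 acyl shift because O9 is silylated; no Heck insertion or amine addition at C11–C13 because the methylene group is masked as the Mannich base.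

Step 15
Reactants: 20 9-O-TBS-13-(dimethylamino)-11,13-dihydrolobatin B
Product: 22 9-O-TBS-lobatin B, via trimethylammonium iodide 21 (not isolated)
Conditions: MeI, MeCN, rt; then aq. NaHCO3, CH2Cl2, rt
Reagents that add atoms: none
Why: Exhaustive N-methylation followed by E1cB (Hofmann-type) elimination of trimethylamine should regenerate the exocyclic α-methylene lactone regiospecifically under bicarbonate, which is too mild for acyl migration or attack on the furanone.

Step 16
Reactants: 22 9-O-TBS-lobatin B
Product: 23 lobatin B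
Conditions: HF·pyridine, pyridine, THF, 0 °C → rt
Reagents that add atoms: none
Why: Acidic fluoride desilylation frees the C9 hydroxyl without base, so the isovalerate should stay on O8 and the α-methylene lactone and furanone are untouched.

## Compound list

1 | (S)-5-(hydroxymethyl)furan-2(5H)-one | O=C1O[C@@H](C=C1)CO | starting material
2 | (S)-5-[(tert-butyldiphenylsilyloxy)methyl]furan-2(5H)-one | O=C1O[C@@H](C=C1)CO[Si](c1ccccc1)(c1ccccc1)C(C)(C)C | intermediate
3 | dimethyl (4R,5R)-2,2-dimethyl-1,3-dioxolane-4,5-dicarboxylate (acetonide of dimethyl L-tartrate) | COC(=O)[C@@H]1OC(C)(C)O[C@H]1C(=O)OC | starting material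
4 | potassium (4R,5R)-5-(methoxycarbonyl)-2,2-dimethyl-1,3-dioxolane-4-carboxylate | COC(=O)[C@@H]1OC(C)(C)O[C@H]1C(=O)[O-].[K+] | intermediate
5 | ethynyltri(propan-2-yl)silane | C#C[Si](C(C)C)(C(C)C)C(C)C | starting material
6 | methyl (4R,5R)-5-(chlorocarbonyl)-2,2-dimethyl-1,3-dioxolane-4-carboxylate (acid chloride) | COC(=O)[C@@H]1OC(C)(C)O[C@H]1C(Cl)=O | intermediate
7 | methyl (4R,5R)-2,2-dimethyl-5-[3-(triisopropylsilyl)prop-2-ynoyl]-1,3-dioxolane-4-carboxylate (ynone ester) | COC(=O)[C@@H]1OC(C)(C)O[C@H]1C(=O)C#C[Si](C(C)C)(C(C)C)C(C)C | intermediate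
8 | methyl (4R,5R)-5-[(2S)-2-hydroxy-4-(triisopropylsilyl)but-3-yn-2-yl]-2,2-dimethyl-1,3-dioxolane-4-carboxylate (9,10-anti tertiary alcohol) | COC(=O)[C@@H]1OC(C)(C)O[C@H]1[C@@](C)(O)C#C[Si](C(C)C)(C(C)C)C(C)C | intermediate
9 | (4R,5R)-5-[(2S)-2-hydroxy-4-(triisopropylsilyl)but-3-yn-2-yl]-2,2-dimethyl-1,3-dioxolane-4-carboxylic acid | OC(=O)[C@@H]1OC(C)(C)O[C@H]1[C@@](C)(O)C#C[Si](C(C)C)(C(C)C)C(C)C | intermediate
10 | silyl-protected trans-lactone acetonide: 6,12-olide with CH2OTBDPS on C6, trans C7 substituent = trans-C8/C9-acetonide whose C9 bears C10(CH3)(OH)–C≡C–Si(iPr)3, all centres as in the target | CC(C)[Si](C(C)C)(C(C)C)C#C[C@](C)(O)[C@@H]1OC(C)(C)O[C@H]1[C@H]1CC(=O)O[C@@H]1CO[Si](c1ccccc1)(c1ccccc1)C(C)(C)C | intermediate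
11 | Mannich base: compound 10 with a CH2NMe2 group on C11, trans to the C7 substituent | CC(C)[Si](C(C)C)(C(C)C)C#C[C@](C)(O)[C@@H]1OC(C)(C)O[C@H]1[C@H]1[C@H](CN(C)C)C(=O)O[C@@H]1CO[Si](c1ccccc1)(c1ccccc1)C(C)(C)C | intermediate
12 | hydroxymethyl lactone with terminal alkyne: compound 11 without both silyl groups | C#C[C@](C)(O)[C@@H]1OC(C)(C)O[C@H]1[C@H]1[C@H](CN(C)C)C(=O)O[C@@H]1CO | intermediate
13 | C5 aldehyde: compound 12 with CHO in place of CH2OH on C6 | C#C[C@](C)(O)[C@@H]1OC(C)(C)O[C@H]1[C@H]1[C@H](CN(C)C)C(=O)O[C@@H]1C=O | intermediate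
14 | (Z)-vinyl iodide acetonide: C6 carries (Z)-CH=C(CH3)I, iodine cis to C6 | C#C[C@](C)(O)[C@@H]1OC(C)(C)O[C@H]1[C@H]1[C@H](CN(C)C)C(=O)O[C@@H]1/C=C(/C)I | intermediate
15 | 8,9,10-triol: compound 14 without the acetonide | C#C[C@](C)(O)[C@H](O)[C@@H](O)[C@H]1[C@H](CN(C)C)C(=O)O[C@@H]1/C=C(/C)I | intermediate
16 | 8-O-isovalerate: compound 15 esterified at O8 with 3-methylbutanoic acid | C#C[C@](C)(O)[C@H](O)[C@@H](OC(=O)CC(C)C)[C@H]1[C@H](CN(C)C)C(=O)O[C@@H]1/C=C(/C)I | intermediate
17 | seco precursor: compound 16 with O9 as tert-butyldimethylsilyl ether, C10–OH free | C#C[C@](C)(O)[C@H](O[Si](C)(C)C(C)(C)C)[C@@H](OC(=O)CC(C)C)[C@H]1[C@H](CN(C)C)C(=O)O[C@@H]1/C=C(/C)I | intermediate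
18 | macrocyclic enynone: ten-membered ring C1–C10 with C3=O, C1≡C2 and Z C4=C5, C10–OH free | O=C1C#C[C@](C)(O)[C@H](O[Si](C)(C)C(C)(C)C)[C@@H](OC(=O)CC(C)C)[C@H]2[C@H](CN(C)C)C(=O)O[C@@H]2/C=C1/C | intermediate
19 | enaminone: compound 18 after addition of diethylamine at C1, C3 and C10 cis on C1=C2 | O=C1/C=C(/N(CC)CC)[C@](C)(O)[C@H](O[Si](C)(C)C(C)(C)C)[C@@H](OC(=O)CC(C)C)[C@H]2[C@H](CN(C)C)C(=O)O[C@@H]2/C=C1/C | intermediate
20 | 9-O-TBS-13-(dimethylamino)-11,13-dihydrolobatin B (6R,7S,8S,9R,10R,11R) | C1(=O)C=C2O[C@]1(C)[C@H](O[Si](C)(C)C(C)(C)C)[C@@H](OC(=O)CC(C)C)[C@H]1[C@H](CN(C)C)C(=O)O[C@@H]1/C=C2/C | intermediate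
21 | trimethylammonium iodide of 20 | C1(=O)C=C2O[C@]1(C)[C@H](O[Si](C)(C)C(C)(C)C)[C@@H](OC(=O)CC(C)C)[C@H]1[C@H](C[N+](C)(C)C)C(=O)O[C@@H]1/C=C2/C.[I-] | intermediate
22 | 9-O-TBS-lobatin B (6R,7S,8S,9R,10R) | C1(=O)C=C2O[C@]1(C)[C@H](O[Si](C)(C)C(C)(C)C)[C@@H](OC(=O)CC(C)C)[C@H]1C(=C)C(=O)O[C@@H]1/C=C2/C | intermediate
23 | lobatin B (6R,7S,8S,9R,10R) | C=C1C(=O)O[C@@H]2/C=C(/C)C3=CC(=O)[C@](C)(O3)[C@H](O)[C@@H](OC(=O)CC(C)C)[C@@H]12 | target

## Step count and risks

Total step count: 16 (steps 1–16). Longest linear sequence: 15 steps (3 → 23, steps 2–16).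

Steps most likely to fail:

1. Step 14 (proposed new method). The ring closure at the acyl(alkynyl)palladium stage may be outrun by oligomerization or by decay of the acylpalladium, because the ten-membered enynone is strained. The fallback uses known reaction types and closes the ring at an sp3 carbinol carbon instead. It sets out from 17: palladium-catalysed reductive carbonylation of the vinyl iodide (Pd(OAc)2, dppp, CO, Et3SiH, Et3N, DMF, 60 °C) should give the (Z)-enal F1. Iodination of the alkyne terminus (N-iodosuccinimide, AgNO3 cat., acetone, the amine kept as its trifluoroacetate) should give the iodoalkyne F2. Intramolecular Nozaki–Hiyama–Kishi coupling (CrCl2, NiCl2 cat., THF, high dilution) should close the ring as the macrocyclic carbinol F3 (C3 epimers, both usable). MnO2 oxidation (CH2Cl2, rt) comes back to the route at 18, which is then isolated and taken through the Et2NH/aqueous AcOH part of step 14 to 20.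

2. Step 12. Discrimination between the two secondary hydroxyls (O8 against O9) may be insufficient, or base may induce an 8→9 acyl shift during the acylation. The fallback sets out from 15: tBu2Si(OTf)2/2,6-lutidine (CH2Cl2, 0 °C) should tie O8 and O10 into the six-membered silylene F4 (the 1,3-diol is preferred over either 1,2-diol). TBSOTf/2,6-lutidine then silylates the only free hydroxyl to give the silylene TBS ether F5. Pyridine-buffered HF·pyridine (THF, 0 °C) removes the silylene but not the TBS ether to give the 8,10-diol F6. Isovaleric anhydride/DMAP then acylates the only secondary hydroxyl and comes back to the route at 17.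

3. Step 4. Addition may go through an open (Felkin–Anh) rather than the chelated transition state, giving wrong or poor facial selectivity at C10. The fallback sets out from acid chloride 6 and inverts the order of the two carbon nucleophiles, so that the same intrinsic preference gives the required epimer. Me2CuLi (THF, −78 °C) should give the methyl ketone F7. Lithium (triisopropylsilyl)acetylide (from 5 and n-BuLi, THF, −78 °C), adding under Felkin–Anh control to the ketone and not the ester, comes back to the route at 8.

## Further compounds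

F1 | step 14 | (Z)-enal: compound 17 with CHO in place of iodine on C4 | C#C[C@](C)(O)[C@H](O[Si](C)(C)C(C)(C)C)[C@@H](OC(=O)CC(C)C)[C@H]1[C@H](CN(C)C)C(=O)O[C@@H]1/C=C(/C)C=O
F2 | step 14 | iodoalkyne: compound F1 with iodine on the alkyne terminus C2 | IC#C[C@](C)(O)[C@H](O[Si](C)(C)C(C)(C)C)[C@@H](OC(=O)CC(C)C)[C@H]1[C@H](CN(C)C)C(=O)O[C@@H]1/C=C(/C)C=O
F3 | step 14 | macrocyclic carbinol: compound 18 with CH(OH) at C3 (both C3 epimers) | OC1C#C[C@](C)(O)[C@H](O[Si](C)(C)C(C)(C)C)[C@@H](OC(=O)CC(C)C)[C@H]2[C@H](CN(C)C)C(=O)O[C@@H]2/C=C1/C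
F4 | step 12 | 8,10-O-(di-tert-butylsilylene) derivative of 15, C9–OH free | C#C[C@]1(C)O[Si](C(C)(C)C)(C(C)(C)C)O[C@H]([C@H]1O)[C@H]1[C@H](CN(C)C)C(=O)O[C@@H]1/C=C(/C)I
F5 | step 12 | 9-O-TBS ether of F4 | C#C[C@]1(C)O[Si](C(C)(C)C)(C(C)(C)C)O[C@H]([C@H]1O[Si](C)(C)C(C)(C)C)[C@H]1[C@H](CN(C)C)C(=O)O[C@@H]1/C=C(/C)I
F6 | step 12 | 9-O-TBS 8,10-diol | C#C[C@](C)(O)[C@H](O[Si](C)(C)C(C)(C)C)[C@@H](O)[C@H]1[C@H](CN(C)C)C(=O)O[C@@H]1/C=C(/C)I
F7 | step 4 | methyl (4R,5R)-5-acetyl-2,2-dimethyl-1,3-dioxolane-4-carboxylate | COC(=O)[C@@H]1OC(C)(C)O[C@H]1C(C)=O
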